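common to all: substrate 2.2 M

| run | temperature | remark | time |
|---|---|---|---|
| alpha | 90 °C | the very flask that is asked about, followed so far |  |
| zeta | 75 °C | run made earlier |  |
| flask | 90 °C |  | 4.0 h |
- alpha (time / min: product / %, substrate / %): 12.0: 14.6, 66.2; 40.0: 26.3, 32.2; 60.0: 29.4, 21.3; 90.0: 30.5, 13.4; 150: 31.6, 8.1; 180: 32.1, 7.4; 240: 32.6, 6.8
- zeta (time / min: product / %, substrate / %): 25.0: 11.3, 80.1; 80.0: 24.6, 53.0; 120: 30.2, 41.2; 180: 34.0, 30.4; 300: 37.8, 16.7; 360: 38.9, 13.5; 480: 39.6, 8.9

(standard deviation of a reading: 0.3 percentage points)
- a species is counted by the substrate in it: one product counts as two
- product taken out counts as made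
- what was read earlier has a scatter of 0.3 percentage points, one standard deviation
- reactions considered so far: substrate <-> dormant form; 2 substrate -> product
- Monday's: at 4.0 h raise the temperature by 25 K, then wait 8.0 h
- Tuesday's: change nothing and wait 8.0 h more
- Friday's: at 4.0 h take out 90% of the product then present, then wait 8.0 h
* product, in percent of the substrate first charged, at 4.0 h
* the remedy with the largest gain of product, or "none" below 2 percentage points (Monday's / Tuesday's / Friday's / none)
* product present, with what was taken out counted in, in percent of the substrate first charged, after Tuesday's
* product present, with what was taken out counted in, in percent of the substrate first charged, after Friday's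

A one-step world has one road from substrate to product, but the flask at 90 °C, followed as the alpha run, has a fork: a free substrate molecule either pairs with another into product or passes into the dormant form, and it may come back.

For whoever takes over the bench: at 240 min the flask reads 32.6% product and 6.8% substrate, so by balance 60.6% is dormant form, the resting state of the charge. I carry the reserve ratio, dormant form over substrate, 8.91, which puts 10.1% of the unconverted pool in the free state.

Product gain per minute, divided by the product of the two bounding substrate fractions, reads 0.0196 /min early and 0.0202 /min in the tail, so the step has not slowed with product standing, and I see no use in taking product out. If the reserve ratio holds while the pool drains, waiting 8.0 h adds 4.1 percentage points, so I expect 36.7% on your return.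

The forecast gives 32.6%, chooses Monday's, and puts Tuesday's at 36.4% and Friday's at 36.4%, a little below my figure. Its ground for heating is that “the dormant form is favoured less when hot”.

The flask gives 32.6%, 35.9% after Tuesday's and 35.9% after Friday's, and Monday's wins with 45 points against 3.3 points for waiting.

    substrate ⇌ dormant form (K = 9.30, k = 3.20 × 10⁻⁴ /s, Ea = 115 kJ/mol, ΔH = −51.0 kJ/mol)
    2 substrate → product (k = 7.00 × 10⁻⁵ /M/s, Ea = 83.0 kJ/mol)
    (constants at 90 °C)

To overturn the forecast's choice of Monday's, a hot run has to show a reserve ratio that does not fall and little product gained. The reserve ratio of the flask stands at 9.48 after 240 min and 9.72 after 2400 min, while product climbs to 45.3%. The neighbouring flask at 105 °C holds 50.2% dormant form over 10.0% substrate after 240 min, a reserve ratio of 5.02 and a free share of 16.6%, and it stands at 39.8% product.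

(The numbers in the tables are calculated from invented constants, noise included.)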